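The rate constants come from no measurement.

Late in these runs, once crystals stand, we expect dissolved product to sit near its solubility, so we ask what rate that state leaves the flask.

    starting material + reagent + product → 2 product (k1 = 3.2 L² mol⁻² s⁻¹)
    crystals ⇌ product, rate k2*(cs2 - [product]) while solid is left; crystals form when [product] > cs2 (cs2 = 25 mM, k2 = 0.32 s⁻¹)
    starting material + reagent → product (k3 = 7.6 × 10⁻⁴ L mol⁻¹ s⁻¹)

| setting | Tuesday's | Saturday's | Friday's | Sunday's |
|---|---|---|---|---|
| starting material | 0.059 M (fed, over 40 s) | 0.059 M | 0.059 M | 0.059 M (fed, over 6.0 min) |
| reagent | 0.0649 M | 0.0649 M (fed, over 6.0 min) | 0.0649 M | 0.0649 M |
| time | 10 min | 10 min | 10 min | 10 min |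
| remark | all else is in the flask from the start; the feed brings no volume worth counting | all else is in the flask from the start; the feed brings no volume worth counting | everything together at the start | all else is in the flask from the start; the feed brings no volume worth counting |

- the flask with the highest amount of product, in percent of the starting material charged ("all alike" if they lie within 1.5 percentage points) (Tuesday's / Saturday's / Friday's / Sunday's / all alike)
- final product, as a percentage of the starting material charged, in Tuesday's
- final product, as a percentage of the starting material charged, in Saturday's
- final product, as a percentage of the starting material charged, in Friday's
- final product, as a percentage of the starting material charged, in Sunday's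

- for product the crystals are counted in
- as a solid, counted per litre of solution: crystals
- run time (Tuesday's): 10 min

We build up Friday's one process at a time. The autocatalytic step, in which starting material and reagent react on product to give more product, makes nothing by itself, since its rate carries c(product) as a factor and Friday's starts without product. Once product is present, its growth time at full charges is

τ = 1 / (autocatalytic constant × c(starting material) × c(reagent)) = 81.6 s.

Adding the plain step, starting material + reagent → product, supplies a seed: by itself, at its starting rate, it gives about 2.96% of the starting material charged in 10 min, and the two steps run equally fast at c(product) = 0.237 mM. Integrating both by partial fractions, with depletion counted, brings c(product) to the solubility in Friday's at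

t_on = 7.92 min.

Adding the crystals, we note that they exchange with the solution in 3.12 s, far shorter than τ, so we hold dissolved product at 25 mM. That leaves a pseudo-second-order reaction:

k_c = 3.2 L² mol⁻² s⁻¹ × 25 mM + 7.6 × 10⁻⁴ L mol⁻¹ s⁻¹ = 0.0808 L mol⁻¹ s⁻¹.

We call this the capped constant, the autocatalytic constant times the solubility plus the plain constant. While crystals stand and both charges are in, ln(c(reagent)/c(starting material)) rises at k_c times the fixed gap 5.90 mM. In Friday's the ratio goes from 1.17 at t_on to 1.25, so

product in Friday's = 59.3%.

As long as reaction during the feed can be neglected, a species fed at a steady rate stands on average at half its charge during the feed, so we reckon that such a feed delays t_on by half its length. For Tuesday's that is 20.0 s, which gives 57.2%, below Friday's by 2.1 percentage points, more than the margin. For Saturday's and Sunday's, this reckoning moves t_on to 10.9 min, later than the end of the run. We therefore expect no crystals and commit to less than 42.4% in each.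

The forecast gave 57.4%, 31.7%, 59.3% and 31.7% in the order asked, named Friday's, and began from this: “Product is autocatalytic and its dissolved level is capped near 25 mM”.

The simulation gives 57.3% for Tuesday's, 31.8% for Saturday's, 59.4% for Friday's and 31.8% for Sunday's, so Friday's holds the most.

In Friday's at 10.0 min, dissolved product is made 0.986 times as fast as it is used up, going into crystals counted as use, and the autocatalytic step uses starting material 110 times as fast as the plain step, with crystals standing at 16.7% of the starting material charged. Carrying k_c = 0.0808 L mol⁻¹ s⁻¹ from that state to the same flask read at 25 min leaves 10.9% of the starting material by reckoning, and that flask reads 10.9%.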